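**Plan**

1. Retrosynthesis: the acetates and silyl ethers come off last; O12 and O13 go back to a C13 enone (enol ether oxidation, hydride reduction); C7–C11 is cut as a Mukaiyama–Michael addition to dienone 5; ring B is cut at C6–C7 with C6–C10 re-closed, which leaves a cyclobutanone; C9–C10 and C20–S are cut as a thiolate Michael/aldol reaction; C4–CH3 as a Grignard addition; the four-membered ring as a ketene [2+2] cycloaddition.
2. Enabling feature: C1, C5, C6 and C10 can be drawn as a cyclobutanone fused to ring A (C1–C2=C3–C4–C5). Inserting C7–C8–C9 between C6 and C10 while the C6–C10 bond breaks gives ring B (C5–C6–C7–C8–C9–C10–C1) with the C6 ketone and the C10=C20 methylene in one event.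
3. Forward order: ring A from 6,6-dimethylfulvene, the four-membered ring from dichloroketene, the C4 carbinol on the rigid bicycle, double substitution of C10, ring B by radical three-carbon ring expansion, then the C11–C15 chain at C7 and adjustment of the oxygens.
4. Stereochemistry: C1/C5 cis from the [2+2] plus enzymatic resolution; C4 by exo methyl addition; C9 by an exo chair aldol; C5 inverted by equilibration to the trans fusion; C7/C11 by an axial, anti-selective Michael addition; C6 by hydride anti to the side chain; C12 by allylic-strain-controlled enol ether oxidation; C13 by Felkin–Anh reduction.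
5. Design choices: the C4 methyl carbinol is made before the ring expansion, because only the folded bicyclo[3.2.0] skeleton delivers methyl to the β face and because an alkylidene at C4 could conjugate with the C6 ketone under base. A phenyl selenide is the radical source, because a β-halo aldehyde would eliminate in the aldol step.

Key step: step 15

Convention: atoms are numbered C1–C15 and C20 as in the plan; β is the face of the bicyclic core that carries H-1, α the opposite face; in the bicyclo[3.2.0] intermediates C10 is locant 7, exo is β and endo is α.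
Assumption: a ketoreductase that accepts ketone 9 and distinguishes its enantiomers can be found in a commercial panel; the configuration it creates at C6 is immaterial, since C6 is re-oxidised in step 10.

**Route**

Step 1
Reactants: 1 acrolein
Product: 2 3-(phenylselanyl)propanal
Conditions: PhSeH, CH2Cl2, 0 → 23 °C
Reagents that add atoms: benzeneselenol, [SeH]c1ccccc1
Why: Uncatalysed conjugate (Michael) addition of the soft selenol to acrolein gives the β-seleno aldehyde, which carries C7–C8–C9 with a C–Se bond as the later radical source and does not eliminate under aldol conditions.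

Step 2
Reactants: 3 (E)-but-2-enal
Product: 4 (E)-6-methylhepta-2,5-dien-4-ol (racemic)
Conditions: (CH3)2C=CHMgBr, THF, −78 → 0 °C; NH4Cl (aq)
Reagents that add atoms: (2-methylprop-1-en-1-yl)magnesium bromide, CC(C)=C[Mg]Br
Why: Grignard 1,2-addition to the enal should give the bis-allylic alcohol with the E geometry of the enal retained.

Step 3
Reactants: 4 (E)-6-methylhepta-2,5-dien-4-ol
Product: 5 (E)-6-methylhepta-2,5-dien-4-one
Conditions: MnO2, CH2Cl2, 23 °C
Reagents that add atoms: none
Why: Allylic alcohol oxidation with activated MnO2 is neutral and selective, so the cross-conjugated dienone should form without double-bond migration.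

Step 4
Reactants: 6 6,6-dimethylfulvene; 7 trichloroacetyl chloride
Product: 8 rac-(1R,5R)-7,7-dichloro-4-(propan-2-ylidene)bicyclo[3.2.0]hept-2-en-6-one (cis-fused)
Conditions: Zn–Cu couple, POCl3, Et2O, 23 °C, slow addition of 7
Reagents that add atoms: none
Why: Dichloroketene made by zinc dechlorination adds to a ring double bond of the fulvene in a thermal ketene–alkene [2+2] cycloaddition, the carbonyl carbon bonding to the ring carbon next to the exocyclic alkene and the suprafacial mode fixing the cis fusion, while POCl3 ties up ZnCl2.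

Step 5
Reactants: 8 dichlorocyclobutanone
Product: 9 rac-(1R,5R)-4-(propan-2-ylidene)bicyclo[3.2.0]hept-2-en-6-one
Conditions: Zn, NH4Cl, MeOH, 23 °C
Reagents that add atoms: none
Why: Zinc reductive dechlorination of the α,α-dichloro ketone under buffered protic conditions removes both chlorines and should leave the diene and the strained ketone untouched.

Step 6
Reactants: 9 racemic ketone
Product: 10 (1R,5R,6R)-4-(propan-2-ylidene)bicyclo[3.2.0]hept-2-en-6-ol (6-endo alcohol)
Conditions: ketoreductase (NADPH-dependent, panel-selected), NADP+ (cat.), i-PrOH, phosphate buffer pH 7, 30 °C, to about half conversion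
Reagents that add atoms: none
Why: Enzymatic kinetic resolution by enantioselective ketone reduction, established for bicyclo[3.2.0]hept-2-en-6-ones, should reduce only the (1R,5R) ketone, with hydride arriving on the convex face.

Step 7
Reactants: 10 endo alcohol
Product: 11 (1R,5R,6R)-4-(propan-2-ylidene)bicyclo[3.2.0]hept-2-en-6-yl acetate
Conditions: Ac2O, pyridine, DMAP (cat.), CH2Cl2, 0 °C
Reagents that add atoms: acetic anhydride, CC(=O)OC(C)=O
Why: DMAP-catalysed acylation masks the cyclobutanol, so that no β-hydroxy ketone or β-alkoxide able to open the four-membered ring by retro-aldol cleavage exists once C4 is a carbonyl.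

Step 8
Reactants: 11 acetate
Product: 12 (1R,5S,6R)-4-oxobicyclo[3.2.0]hept-2-en-6-yl acetate
Conditions: O3, CH2Cl2–MeOH, pyridine, −78 °C (Sudan Red 7B end point); Me2S
Reagents that add atoms: ozone, [O-][O+]=O
Why: Ozonolysis with reductive work-up attacks the electron-rich tetrasubstituted exocyclic alkene first, and the cyclopentenone so formed deactivates C2=C3, so the reaction should stop at the enone.

Step 9
Reactants: 12 enone acetate
Product: 13 (1R,4S,5S,6R)-4-methylbicyclo[3.2.0]hept-2-ene-4,6-diol (4-methyl exo; both hydroxyls endo)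
Conditions: MeMgBr (5 equiv), CeCl3, THF, −78 → 0 °C
Reagents that add atoms: methylmagnesium bromide, C[Mg]Br
Why: Cerium-modified Grignard 1,2-addition to the enone occurs on the convex (β) face of the folded bicycle, placing methyl β and hydroxyl α at C4 as in the target, and the excess reagent cleaves the acetate only after the carbonyl is consumed.

Step 10
Reactants: 13 diol
Product: 14 (1R,4S,5R)-4-hydroxy-4-methylbicyclo[3.2.0]hept-2-en-6-one
Conditions: Dess–Martin periodinane, NaHCO3, CH2Cl2, 0 → 23 °C
Reagents that add atoms: none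
Why: Dess–Martin oxidation returns the secondary cyclobutanol to the ketone under buffered conditions, while the tertiary allylic alcohol can be neither oxidised nor transposed.

Step 11
Reactants: 14 hydroxy ketone
Product: 15 (1R,4S,5R)-4-(tert-butyldimethylsilyloxy)-4-methylbicyclo[3.2.0]hept-2-en-6-one
Conditions: TBSOTf, 2,6-lutidine, CH2Cl2, 0 °C
Reagents that add atoms: tert-butyldimethylsilyl trifluoromethanesulfonate, CC(C)(C)[Si](C)(C)OS(=O)(=O)C(F)(F)F
Why: Silyl triflate etherification of the tertiary alcohol blocks retro-aldol and alkoxide chemistry in the enolate steps that follow and gives a group meant to last to the final step.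

Step 12
Reactants: 15 silyloxy ketone
Product: 18 (1R,4S,5R)-4-(tert-butyldimethylsilyloxy)-4-methyl-7-methylidenebicyclo[3.2.0]hept-2-en-6-one, via Mannich base 16 (not isolated), via methiodide 17 (not isolated)
Conditions: LiN(i-Pr)2, THF, −78 °C; CH2=NMe2 I, −78 → 23 °C; MeI; NaHCO3 (aq), CH2Cl2
Reagents that add atoms: N,N-dimethylmethyleneiminium iodide, C=[N+](C)C.[I-]
Why: Kinetic deprotonation at the C10 methylene (C5 is a hindered ring-fusion methine), Mannich aminomethylation on the convex face, quaternisation and mild base-induced β-elimination should give the α-methylene ketone.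

Step 13
Reactants: 18 α-methylene ketone; 2 3-(phenylselanyl)propanal
Product: 20 (1R,4S,5R,7S)-7-[(1R)-1-hydroxy-3-(phenylselanyl)propyl]-7-(phenylsulfanylmethyl)-4-(tert-butyldimethylsilyloxy)-4-methylbicyclo[3.2.0]hept-2-en-6-one, via aluminium enolate 19 (not isolated)
Conditions: Me3Al, PhSH, CH2Cl2, 0 °C; 18, THF, −78 °C; then 2, −78 °C
Reagents that add atoms: benzenethiol (delivered as Me2AlSPh), Sc1ccccc1
Why: Tandem thia-Michael/aldol reaction, in which the aluminium thiolate adds to the exocyclic enone to give the C10 enolate regiospecifically and this adds to the aldehyde through a closed chair (Zimmerman–Traxler) transition state on the convex face with the aldehyde chain equatorial, which should set C9 as R and make C10 quaternary.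

Step 14
Reactants: 20 aldol
Product: 21 9-O-tert-butyldimethylsilyl ether of 20 (C10 bearing CH2SPh and the (1R)-1-silyloxy-3-(phenylselanyl)propyl group)
Conditions: TBSOTf, 2,6-lutidine, CH2Cl2, −78 → 0 °C
Reagents that add atoms: tert-butyldimethylsilyl trifluoromethanesulfonate, CC(C)(C)[Si](C)(C)OS(=O)(=O)C(F)(F)F
Why: Silyl triflate etherification of the hindered secondary alcohol prevents retro-aldol cleavage and protects O9 to the end.

Step 15
Reactants: 21 cyclobutanone with C10 phenylsulfanylmethyl and 3-(phenylselanyl)-1-silyloxypropyl groups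
Product: 22 (1R,4S,5R,9R)-4,9-bis(tert-butyldimethylsilyloxy)-4-methyl-10-methylene-cis-fused hydroazulen-6-one (H-1 and H-5 both β; 4α-OSi, 4β-CH3, 9β-OSi; C2=C3)
Conditions: Bu3SnH (1.3 equiv), AIBN (cat.), PhH (5 mM), 80 °C, syringe-pump addition
Reagents that add atoms: none
Why: The tin radical abstracts the phenylselanyl group to give the primary C7 radical, which attacks the cyclobutanone carbon C6 through a five-membered transition state from the convex face on which the C9 tether sits; the bicyclic alkoxy radical then undergoes β-scission of C6–C10, and the tertiary C10 radical expels phenylthiyl, which takes hydrogen from the stannane and carries the chain. The closest known reaction type is the Dowd–Beckwith ring expansion of α-(ω-haloalkyl) cyclobutanones to cycloheptanones, here with a selenide as radical source and β-elimination of a thiyl radical as the terminating event. Ring B is therefore closed by three-carbon ring expansion of the four-membered ring (addition to C=O followed by fragmentation), not by end-to-end cyclisation. No stereocentre is created: C1, C4, C5 and C9 are carried through, C10 becomes trigonal and the ring fusion stays cis. The step needs cleavage of C6–C10 and not C6–C5, which the more substituted C10 radical, its irreversible loss of thiyl and the release of cyclobutane strain should secure. It also needs carbonyl attack in preference to addition to C2=C3 or reduction of the C7 radical, which the short tether and a low stannane concentration should secure.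

Step 16
Reactants: 22 cis-fused ketone
Product: 23 (1R,4S,5S,9R)-trans-fused ketone (H-1 β, H-5 α; otherwise as 22)
Conditions: DBU (0.2 equiv), PhMe, 23 °C
Reagents that add atoms: none
Why: Base-mediated epimerisation through the C5–C6 enolate should equilibrate to the trans fusion, expected to be the more stable one for a 6-oxo hydroazulene and favoured further because it moves ring B off the face of the 4α silyloxy group; the tertiary silyloxy group is a poor leaving group for β-elimination under an amidine base.

Step 17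
Reactants: 23 trans-fused ketone
Product: 24 6-(triethylsilyloxy)-6,7-ene (C6=C7 enol silane of 23)
Conditions: LiN(i-Pr)2, THF, −78 °C; Et3SiCl, Et3N, −78 → 0 °C
Reagents that add atoms: chlorotriethylsilane, CC[Si](Cl)(CC)CC
Why: Kinetic enolisation removes a proton from the C7 methylene and not from the hindered C5 methine next to quaternary C4, and O-silylation fixes the C6=C7 enol ether.

Step 18
Reactants: 24 enol silane; 5 (E)-6-methylhepta-2,5-dien-4-one
Product: 25 trans-fused 6-ketone carrying at C7 (α) the (Z)-CH(CH3)–CH=C(OSiEt3)–CH=C(CH3)2 chain (C8 and the C11 methyl anti; configuration at C7 and C11 as in the target)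
Conditions: 5 (1.3 equiv), Ph3CSbCl6 (5 mol%), CH2Cl2, −78 °C; pyridine quench
Reagents that add atoms: none
Why: Trityl-cation-catalysed Mukaiyama–Michael addition with silyl transfer, in which the enol silane attacks the less substituted β-carbon of the dienone through an open synclinal transition state (anti adduct, as is usual for cyclic enol silanes and (E)-enones) and bonds axially on the α face of C7, opposite the pseudo-axial 9β silyloxy group; the C13 ketone emerges masked as its triethylsilyl dienol ether.

Step 19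
Reactants: 25 Michael adduct
Product: 26 6α-alcohol of 25 (6,7-cis)
Conditions: Li[BH(s-Bu)3], THF, −78 °C; H2O
Reagents that add atoms: none
Why: The bulky trialkylborohydride should reduce the only free ketone from the β face, anti to the adjacent axial α side chain, giving the 6,7-cis alcohol before C7 can epimerise, while the silyl dienol ether is inert to hydride.

Step 20
Reactants: 26 6α-alcohol
Product: 27 6-O-tert-butyldimethylsilyl ether of 26
Conditions: TBSOTf, 2,6-lutidine, CH2Cl2, −78 → −20 °C
Reagents that add atoms: tert-butyldimethylsilyl trifluoromethanesulfonate, CC(C)(C)[Si](C)(C)OS(=O)(=O)C(F)(F)F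
Why: Silyl triflate etherification of the hindered alcohol distinguishes O6 from the side-chain oxygens that will be acetylated, and the dienol ether should survive the buffered conditions.

Step 21
Reactants: 27 silyl dienol ether
Product: 29 12-(triethylsilyloxy)-13-oxo-14-ene (α-silyloxy enone; O12 syn to the C11 methyl), via silyloxy epoxide 28 (not isolated)
Conditions: dimethyldioxirane (1.05 equiv), acetone–CH2Cl2, −78 → 0 °C
Reagents that add atoms: dimethyldioxirane, CC1(C)OO1
Why: Rubottom oxidation, in which the dioxirane epoxidises the silyl enol ether (by far the most electron-rich alkene) on the face set by allylic 1,3-strain (H-11 eclipsing the enol ether, attack from the methyl side) and the silyloxy epoxide rearranges with silyl migration to the α-silyloxy enone.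

Step 22
Reactants: 29 α-silyloxy enone
Product: 30 13-alcohol (12,13-syn; O12 triethylsilyl)
Conditions: Li[BH(s-Bu)3], THF, −78 °C; H2O
Reagents that add atoms: none
Why: 1,2-Reduction of the β,β-disubstituted enone by the bulky hydride under Felkin–Anh control of the adjacent silyloxy stereocentre should give the 12,13-syn allylic alcohol, and a silyl shift between O12 and O13 would be harmless because both are freed next.

Step 23
Reactants: 30 mono-silylated diol
Product: 31 12,13-diol (4,6,9-tris-O-tert-butyldimethylsilyl)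
Conditions: HF·pyridine, pyridine, THF, 0 °C
Reagents that add atoms: none
Why: Buffered fluoride desilylation removes the secondary triethylsilyl ether much faster than the hindered tert-butyldimethylsilyl ethers, so only the 12,13-diol should be released.

Step 24
Reactants: 31 diol
Product: 32 12,13-diacetate (4,6,9-tris-O-tert-butyldimethylsilyl)
Conditions: Ac2O, pyridine, DMAP (cat.), CH2Cl2, 0 → 23 °C
Reagents that add atoms: acetic anhydride, CC(=O)OC(C)=O
Why: DMAP-catalysed acetylation esterifies the two secondary hydroxyls, and no other free hydroxyl is present.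

Step 25
Reactants: 32 tris-silyl diacetate
Product: 33 target CNP0269663.3
Conditions: Bu4NF, AcOH, THF, 23 → 45 °C
Reagents that add atoms: none
Why: Acetic-acid-buffered fluoride desilylation should cleave the three silyl ethers without acetate migration or ionisation of the tertiary allylic alcohol.

**Compound list**

1 | acrolein | C=CC=O | starting material
2 | 3-(phenylselanyl)propanal | O=CCC[Se]c1ccccc1 | intermediate
3 | (E)-but-2-enal | C/C=C/C=O | starting material
4 | (E)-6-methylhepta-2,5-dien-4-ol (racemic) | C/C=C/C(O)C=C(C)C | intermediate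
5 | (E)-6-methylhepta-2,5-dien-4-one | C/C=C/C(=O)C=C(C)C | intermediate
6 | 6,6-dimethylfulvene | CC(C)=C1C=CC=C1 | starting material
7 | trichloroacetyl chloride | ClC(=O)C(Cl)(Cl)Cl | starting material
8 | rac-(1R,5R)-7,7-dichloro-4-(propan-2-ylidene)bicyclo[3.2.0]hept-2-en-6-one (one enantiomer drawn) | ClC1(Cl)C(=O)[C@@H]2[C@H]1C=CC2=C(C)C | intermediate
9 | rac-(1R,5R)-4-(propan-2-ylidene)bicyclo[3.2.0]hept-2-en-6-one (one enantiomer drawn) | C1C(=O)[C@@H]2[C@H]1C=CC2=C(C)C | intermediate
10 | (1R,5R,6R)-4-(propan-2-ylidene)bicyclo[3.2.0]hept-2-en-6-ol (endo alcohol) | C1[C@@H](O)[C@@H]2[C@H]1C=CC2=C(C)C | intermediate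
11 | (1R,5R,6R)-4-(propan-2-ylidene)bicyclo[3.2.0]hept-2-en-6-yl acetate | C1[C@@H](OC(C)=O)[C@@H]2[C@H]1C=CC2=C(C)C | intermediate
12 | (1R,5S,6R)-4-oxobicyclo[3.2.0]hept-2-en-6-yl acetate | C1[C@@H](OC(C)=O)[C@@H]2[C@H]1C=CC2=O | intermediate
13 | (1R,4S,5S,6R)-4-methylbicyclo[3.2.0]hept-2-ene-4,6-diol | C1[C@@H](O)[C@@H]2[C@H]1C=C[C@]2(C)O | intermediate
14 | (1R,4S,5R)-4-hydroxy-4-methylbicyclo[3.2.0]hept-2-en-6-one | C1C(=O)[C@@H]2[C@H]1C=C[C@]2(C)O | intermediate
15 | (1R,4S,5R)-4-(tert-butyldimethylsilyloxy)-4-methylbicyclo[3.2.0]hept-2-en-6-one | C1C(=O)[C@@H]2[C@H]1C=C[C@]2(C)O[Si](C)(C)C(C)(C)C | intermediate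
16 | 7-exo-(dimethylaminomethyl) derivative of 15 (Mannich base) | CN(C)C[C@@H]1C(=O)[C@@H]2[C@H]1C=C[C@]2(C)O[Si](C)(C)C(C)(C)C | intermediate (not isolated)
17 | trimethylammonium iodide of 16 (methiodide) | C[N+](C)(C)C[C@@H]1C(=O)[C@@H]2[C@H]1C=C[C@]2(C)O[Si](C)(C)C(C)(C)C.[I-] | intermediate (not isolated)
18 | (1R,4S,5R)-4-(tert-butyldimethylsilyloxy)-4-methyl-7-methylidenebicyclo[3.2.0]hept-2-en-6-one | C=C1C(=O)[C@@H]2[C@H]1C=C[C@]2(C)O[Si](C)(C)C(C)(C)C | intermediate
19 | dimethylaluminium C6=C10 enolate bearing CH2SPh at C10 | C1(CSc3ccccc3)=C(O[Al](C)C)[C@@H]2[C@H]1C=C[C@]2(C)O[Si](C)(C)C(C)(C)C | intermediate (not isolated)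
20 | (1R,4S,5R,7S)-7-[(1R)-1-hydroxy-3-(phenylselanyl)propyl]-7-(phenylsulfanylmethyl)-4-(tert-butyldimethylsilyloxy)-4-methylbicyclo[3.2.0]hept-2-en-6-one | c4ccccc4[Se]CC[C@@H](O)[C@]1(CSc3ccccc3)C(=O)[C@@H]2[C@H]1C=C[C@]2(C)O[Si](C)(C)C(C)(C)C | intermediate
21 | 9-O-tert-butyldimethylsilyl ether of 20 (ring-expansion precursor) | c4ccccc4[Se]CC[C@@H](O[Si](C)(C)C(C)(C)C)[C@]1(CSc3ccccc3)C(=O)[C@@H]2[C@H]1C=C[C@]2(C)O[Si](C)(C)C(C)(C)C | intermediate
22 | (1R,4S,5R,9R)-cis-fused 4α,9β-bis(tert-butyldimethylsilyloxy)-4β-methyl-10-methylene-hydroazulen-6-one | C=C1[C@H](O[Si](C)(C)C(C)(C)C)CCC(=O)[C@@H]2[C@H]1C=C[C@]2(C)O[Si](C)(C)C(C)(C)C | intermediate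
23 | (1R,4S,5S,9R)-trans-fused isomer of 22 (H-5 α) | C=C1[C@H](O[Si](C)(C)C(C)(C)C)CCC(=O)[C@H]2[C@H]1C=C[C@]2(C)O[Si](C)(C)C(C)(C)C | intermediate
24 | C6=C7 triethylsilyl enol ether of 23 | C=C1[C@H](O[Si](C)(C)C(C)(C)C)CC=C(O[Si](CC)(CC)CC)[C@H]2[C@H]1C=C[C@]2(C)O[Si](C)(C)C(C)(C)C | intermediate
25 | trans-fused 6-ketone with the 7α (Z)-3-(triethylsilyloxy)-1,5-dimethylhexa-2,4-dienyl chain (Michael adduct) | C=C1[C@H](O[Si](C)(C)C(C)(C)C)C[C@@H]([C@@H](C)/C=C(\O[Si](CC)(CC)CC)C=C(C)C)C(=O)[C@H]2[C@H]1C=C[C@]2(C)O[Si](C)(C)C(C)(C)C | intermediate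
26 | 6α-alcohol of 25 | C=C1[C@H](O[Si](C)(C)C(C)(C)C)C[C@@H]([C@@H](C)/C=C(\O[Si](CC)(CC)CC)C=C(C)C)[C@@H](O)[C@H]2[C@H]1C=C[C@]2(C)O[Si](C)(C)C(C)(C)C | intermediate
27 | 6-O-tert-butyldimethylsilyl ether of 26 | C=C1[C@H](O[Si](C)(C)C(C)(C)C)C[C@@H]([C@@H](C)/C=C(\O[Si](CC)(CC)CC)C=C(C)C)[C@@H](O[Si](C)(C)C(C)(C)C)[C@H]2[C@H]1C=C[C@]2(C)O[Si](C)(C)C(C)(C)C | intermediate
28 | 12,13-epoxide of 27 (13-triethylsilyloxy oxirane) | C=C1[C@H](O[Si](C)(C)C(C)(C)C)C[C@@H]([C@@H](C)[C@@H]3O[C@@]3(O[Si](CC)(CC)CC)C=C(C)C)[C@@H](O[Si](C)(C)C(C)(C)C)[C@H]2[C@H]1C=C[C@]2(C)O[Si](C)(C)C(C)(C)C | intermediate (not isolated)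
29 | 12-(triethylsilyloxy)-13-oxo-14-ene, 4,6,9-tris-O-tert-butyldimethylsilyl | C=C1[C@H](O[Si](C)(C)C(C)(C)C)C[C@@H]([C@@H](C)[C@H](O[Si](CC)(CC)CC)C(=O)C=C(C)C)[C@@H](O[Si](C)(C)C(C)(C)C)[C@H]2[C@H]1C=C[C@]2(C)O[Si](C)(C)C(C)(C)C | intermediate
30 | 13-alcohol of 29 (12,13-syn; O12 triethylsilyl) | C=C1[C@H](O[Si](C)(C)C(C)(C)C)C[C@@H]([C@@H](C)[C@H](O[Si](CC)(CC)CC)[C@H](C=C(C)C)O)[C@@H](O[Si](C)(C)C(C)(C)C)[C@H]2[C@H]1C=C[C@]2(C)O[Si](C)(C)C(C)(C)C | intermediate
31 | 12,13-diol, 4,6,9-tris-O-tert-butyldimethylsilyl | C=C1[C@H](O[Si](C)(C)C(C)(C)C)C[C@@H]([C@@H](C)[C@H](O)[C@H](C=C(C)C)O)[C@@H](O[Si](C)(C)C(C)(C)C)[C@H]2[C@H]1C=C[C@]2(C)O[Si](C)(C)C(C)(C)C | intermediate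
32 | 12,13-diacetate, 4,6,9-tris-O-tert-butyldimethylsilyl | C=C1[C@H](O[Si](C)(C)C(C)(C)C)C[C@@H]([C@@H](C)[C@H](OC(C)=O)[C@H](C=C(C)C)OC(C)=O)[C@@H](O[Si](C)(C)C(C)(C)C)[C@H]2[C@H]1C=C[C@]2(C)O[Si](C)(C)C(C)(C)C | intermediate
33 | CNP0269663.3: (1R,4S,5R,6R,7S,9R)-7-[(2R,3S,4S)-3,4-diacetoxy-6-methylhept-5-en-2-yl]-4-methyl-10-methylene-trans-fused hydroazul-2-ene-4,6,9-triol (locants of the plan) | C=C1[C@H](O)C[C@@H]([C@@H](C)[C@H](OC(C)=O)[C@H](C=C(C)C)OC(C)=O)[C@@H](O)[C@H]2[C@H]1C=C[C@]2(C)O | target

**Count and risks**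

Total step count: 25. Longest linear sequence: 22 steps (steps 4–25, from 6 and 7); aldehyde 2 (step 1) and dienone 5 (steps 2–3) are made separately.

Most likely to fail:

Step 15. Hydrogen transfer from the stannane may reduce the C7 radical before it reaches C6 (the C9 silyloxy group has to lie over the concave face in the cyclisation transition state), or the alkoxy radical may fragment toward C5. The fallback makes the same two bond changes in the polar manifold, as a Barbier cyclisation followed by a Grob fragmentation. It sets out from 18: the thiolate Michael/aldol of step 13 would be run with 3-chloropropanal to give the chloro aldol F1, which TBSOTf/2,6-lutidine would turn into the silyl ether F2 and NaI in acetone into the iodide F3. SmI2/HMPA in THF would then close C6–C7 by intramolecular Barbier addition to give the tricyclic cyclobutanol F4. S-Methylation with MeOSO2CF3 would give the sulfonium salt F5, and KN(SiMe3)2 would fragment its alkoxide (C6–C10 cleaved, C10=C20 formed). The fallback returns to the route at 22.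

Step 18. The electrophile may bond on the β face of C7, the anti relative topicity may erode, or the dienone may be lost to Nazarov-type or oligomerisation pathways under the Lewis acid. The fallback puts C11 under auxiliary control and builds the enone afterwards. It sets out from 24: TiCl4-mediated Mukaiyama–Michael addition to (R)-4-benzyl-3-[(E)-but-2-enoyl]oxazolidin-2-one (chelated s-cis imide, attack opposite the benzyl group) would give the imide F6. Li[BH(s-Bu)3] would give the 6α-alcohol F7, TBSOTf its silyl ether F8, Me2AlN(OMe)Me the Weinreb amide F9 and (CH3)2C=CHMgBr the enone F10. Kinetic enolisation toward C12 with KN(SiMe3)2 and trapping with Et3SiCl returns to the route at 27.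

Step 13. The α-methylene cyclobutanone may polymerise or dimerise, the thiolate addition may reverse before the aldol, or facial and chair control at C9 may erode. The fallback introduces the two C10 substituents one at a time without the enone. It sets out from 15: LiN(i-Pr)2/Me3SiCl would give the silyl enol ether F11, which with PhSCH2Cl and catalytic ZnBr2 (α-phenylthiomethylation of an enol silane) would give the exo phenylsulfanylmethyl ketone F12. Deprotonation at C10 with LiN(i-Pr)2 at −78 °C and addition of aldehyde 2 through the same closed transition state returns to the route at 20.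

Further compounds
F1 | step 15 | 7-[(1R)-3-chloro-1-hydroxypropyl] analogue of 20 (chloro aldol) | ClCC[C@@H](O)[C@]1(CSc3ccccc3)C(=O)[C@@H]2[C@H]1C=C[C@]2(C)O[Si](C)(C)C(C)(C)C
F2 | step 15 | 9-O-tert-butyldimethylsilyl ether of F1 | ClCC[C@@H](O[Si](C)(C)C(C)(C)C)[C@]1(CSc3ccccc3)C(=O)[C@@H]2[C@H]1C=C[C@]2(C)O[Si](C)(C)C(C)(C)C
F3 | step 15 | iodide analogue of 21 (3-iodo-1-silyloxypropyl at C10) | ICC[C@@H](O[Si](C)(C)C(C)(C)C)[C@]1(CSc3ccccc3)C(=O)[C@@H]2[C@H]1C=C[C@]2(C)O[Si](C)(C)C(C)(C)C
F4 | step 15 | tricyclic cyclobutanol with the C6–C7 bond closed (C6–OH endo) | C1C[C@@H](O[Si](C)(C)C(C)(C)C)[C@]2(CSc3ccccc3)[C@@]1(O)[C@@H]4[C@H]2C=C[C@]4(C)O[Si](C)(C)C(C)(C)C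
F5 | step 15 | S-methyl sulfonium trifluoromethanesulfonate of F4 | C1C[C@@H](O[Si](C)(C)C(C)(C)C)[C@]2(C[S+](C)c3ccccc3)[C@@]1(O)[C@@H]4[C@H]2C=C[C@]4(C)O[Si](C)(C)C(C)(C)C.[O-]S(=O)(=O)C(F)(F)F
F6 | step 18 | Michael adduct of 24 with the (R)-4-benzyl N-crotonoyl oxazolidinone (6-ketone, imide) | C=C1[C@H](O[Si](C)(C)C(C)(C)C)C[C@@H]([C@@H](C)CC(=O)N3[C@H](Cc4ccccc4)COC3=O)C(=O)[C@H]2[C@H]1C=C[C@]2(C)O[Si](C)(C)C(C)(C)C
F7 | step 18 | 6α-alcohol of F6 | C=C1[C@H](O[Si](C)(C)C(C)(C)C)C[C@@H]([C@@H](C)CC(=O)N3[C@H](Cc4ccccc4)COC3=O)[C@@H](O)[C@H]2[C@H]1C=C[C@]2(C)O[Si](C)(C)C(C)(C)C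
F8 | step 18 | 6-O-tert-butyldimethylsilyl ether of F7 | C=C1[C@H](O[Si](C)(C)C(C)(C)C)C[C@@H]([C@@H](C)CC(=O)N3[C@H](Cc4ccccc4)COC3=O)[C@@H](O[Si](C)(C)C(C)(C)C)[C@H]2[C@H]1C=C[C@]2(C)O[Si](C)(C)C(C)(C)C
F9 | step 18 | C13 N-methoxy-N-methylamide (Weinreb amide) | C=C1[C@H](O[Si](C)(C)C(C)(C)C)C[C@@H]([C@@H](C)CC(=O)N(C)OC)[C@@H](O[Si](C)(C)C(C)(C)C)[C@H]2[C@H]1C=C[C@]2(C)O[Si](C)(C)C(C)(C)C
F10 | step 18 | 13-oxo-14-ene (12-unsubstituted enone) | C=C1[C@H](O[Si](C)(C)C(C)(C)C)C[C@@H]([C@@H](C)CC(=O)C=C(C)C)[C@@H](O[Si](C)(C)C(C)(C)C)[C@H]2[C@H]1C=C[C@]2(C)O[Si](C)(C)C(C)(C)C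
F11 | step 13 | C6=C10 trimethylsilyl enol ether of 15 | C1=C(O[Si](C)(C)C)[C@@H]2[C@H]1C=C[C@]2(C)O[Si](C)(C)C(C)(C)C
F12 | step 13 | 7-exo-(phenylsulfanylmethyl) derivative of 15 | c3ccccc3SC[C@@H]1C(=O)[C@@H]2[C@H]1C=C[C@]2(C)O[Si](C)(C)C(C)(C)C
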